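**Assumption:** commercial (−)-epigallocatechin (EGC, green-tea grade) is the only chiral starting material, and 3,4,5-tris(benzyloxy)benzoic acid is bought. "Upper unit" means the flavan with the free 3-OH, "lower unit" the flavan carrying the gallate. The target is read as epigallocatechin-(4β→6)-epigallocatechin 3-O-gallate (upper 2R,3R,4S; lower 2R,3R).

## Retrosynthetic overview

1. Target 10 ⇒ protected dimer 9 (thirteen O-benzyl groups, Br at C8 of the lower unit) by one global hydrogenolysis.
2. 9 ⇒ interflavan bond C4(upper)–C6(lower), made by a nickel-mediated reductive union of two electrophiles: the C4 ether/chloride 7/8 and the C6 aryl iodide 6. C4, natively a benzylic cation, reacts here as a benzylic radical/carbanion equivalent and is arylated anti to the 3-OH (4β).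
3. 6 ⇒ 4 (Br at C8 as blocking group, then I at C6); 7 ⇒ 2 (DDQ, MeOH).
4. 4 ⇒ 2 + tri-O-benzylgallic acid 3 (esterification of the 3-OH); 2 ⇒ EGC 1 (five-fold O-benzylation).
5. No ring is formed: rings A, C and B of both units and four of the five stereocentres come from 1; only C4 of the upper unit is new.

## Route

Step 1
Reactants: 1 (−)-epigallocatechin (EGC)
Product: 2 5,7,3′,4′,5′-penta-O-benzyl-epigallocatechin
Conditions: BnBr (5.5 equiv), K2CO3 (6 equiv), degassed DMF, Ar, 0 → 25 °C
Reagents that add atoms: benzyl bromide, BrCc1ccccc1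
Why: Williamson ether synthesis, in which the five phenols are deprotonated by K2CO3 and O-benzylated by SN2 while the much less acidic secondary 3-OH and both stereocentres stay untouched (no new stereocentre).

Step 2
Reactants: 2 5,7,3′,4′,5′-penta-O-benzyl-epigallocatechin; 3 3,4,5-tris(benzyloxy)benzoic acid
Product: 4 octa-O-benzyl-EGCG
Conditions: 3 (1.5 equiv), DCC (1.6 equiv), DMAP (0.3 equiv), CH2Cl2, 0 → 25 °C
Reagents that add atoms: none
Why: Steglich esterification, in which the DCC-activated acid is passed by DMAP to the axial 3-OH and the C3–O bond is not broken, so C3 keeps its configuration.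

Step 3
Reactants: 4 octa-O-benzyl-EGCG
Product: 6 8-bromo-6-iodo-octa-O-benzyl-EGCG, via 8-bromo-octa-O-benzyl-EGCG 5 (not isolated)
Conditions: NBS (1.0 equiv), CH2Cl2, −78 → 0 °C; then NIS (1.3 equiv), TFA (0.3 equiv), 0 → 25 °C, dark
Reagents that add atoms: N-bromosuccinimide, O=C1CCC(=O)N1Br; N-iodosuccinimide, O=C1CCC(=O)N1I
Why: Electrophilic aromatic halogenation, in which the phloroglucinol-type ring A is far more electron-rich than ring B or the galloyl ring, NBS takes the less hindered C8 first (the usual site in benzylated flavan-3-ols) and the only remaining ring A position, C6, is then iodinated, with no stereocentre involved.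

Step 4
Reactants: 2 5,7,3′,4′,5′-penta-O-benzyl-epigallocatechin
Product: 7 4β-methoxy-penta-O-benzyl-epigallocatechin
Conditions: DDQ (2 equiv), MeOH (10 equiv), CH2Cl2, 25 °C
Reagents that add atoms: methanol, CO
Why: DDQ benzylic oxidation (hydride abstraction at C4, stabilised by the 5,7-dialkoxy ring A) followed by capture of the cation by methanol anti to the axial 3-OH gives the 3,4-trans ether, whose C4 configuration does not matter because C4 becomes planar again in step 5.

Step 5
Reactants: 7 4β-methoxy-penta-O-benzyl-epigallocatechin; 6 8-bromo-6-iodo-octa-O-benzyl-EGCG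
Product: 9 penta-O-benzyl-epigallocatechin-(4β→6)-(8-bromo-octa-O-benzyl-EGCG), via 4β-chloro-penta-O-benzyl-epigallocatechin 8 (not isolated)
Conditions: 7 (1.5 equiv, added slowly), TMSCl (2 equiv), NiBr2(dme) (20 mol %), 2,2′-bipyridine (24 mol %), Mn powder (3 equiv), DMA, 0 → 25 °C; aq. NH4Cl work-up
Reagents that add atoms: chlorotrimethylsilane, C[Si](C)(C)Cl (supplies the chlorine of intermediate 8 only; no reagent atom remains in 9)
Why: Proposed new method: TMSCl turns the acetal-like, 2,4,6-trioxygenated-benzylic C4 methyl ether into the labile chloride 8, zerovalent nickel (made from NiBr2 by Mn) inserts into the C–I bond of 6 well before the more hindered C–Br bond, low-valent nickel abstracts chlorine from 8 to give the planar C4 benzylic radical, this radical is captured by the aryl-nickel species on the β face, anti to the axial 3-OH and to the 2-aryl group, and reductive elimination from trivalent nickel forms the C4–C6 bond with the 4β (3,4-trans) configuration of the target, so that C4, which natively reacts as a cation, is used as a carbanion/radical equivalent against a second electrophile; the closest known reaction type is the nickel-catalysed reductive cross-electrophile coupling of secondary benzylic chlorides or glycosyl halides with aryl iodides (C-aryl glycoside synthesis).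

Step 6
Reactants: 9 penta-O-benzyl-epigallocatechin-(4β→6)-(8-bromo-octa-O-benzyl-EGCG)
Product: 10 epigallocatechin-(4β→6)-epigallocatechin 3-O-gallate (target)
Conditions: H2 (1 atm), Pd(OH)2/C, Et3N (1.1 equiv), THF/MeOH/H2O, 25 °C; filtration, lyophilisation
Reagents that add atoms: none
Why: Catalytic hydrogenolysis cleaves all thirteen benzyl ethers and the aryl C–Br bond (Et3N takes up the HBr so that the acid-labile interflavan bond survives) without touching the ester or any stereocentre.

## Compound list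

1 | (−)-epigallocatechin, EGC (2R,3R) | O[C@@H]1Cc2c(O)cc(O)cc2O[C@@H]1c1cc(O)c(O)c(O)c1 | starting material

2 | 5,7,3′,4′,5′-penta-O-benzyl-(−)-epigallocatechin, free 3-OH (2R,3R) | O[C@@H]1Cc2c(OCc3ccccc3)cc(OCc3ccccc3)cc2O[C@@H]1c1cc(OCc2ccccc2)c(OCc2ccccc2)c(OCc2ccccc2)c1 | intermediate

3 | 3,4,5-tris(benzyloxy)benzoic acid (tri-O-benzylgallic acid) | OC(=O)c1cc(OCc2ccccc2)c(OCc2ccccc2)c(OCc2ccccc2)c1 | starting material

4 | octa-O-benzyl-EGCG: (2R,3R)-5,7-bis(benzyloxy)-2-[3,4,5-tris(benzyloxy)phenyl]chroman-3-yl 3,4,5-tris(benzyloxy)benzoate | O=C(O[C@@H]1Cc2c(OCc3ccccc3)cc(OCc3ccccc3)cc2O[C@@H]1c1cc(OCc2ccccc2)c(OCc2ccccc2)c(OCc2ccccc2)c1)c1cc(OCc2ccccc2)c(OCc2ccccc2)c(OCc2ccccc2)c1 | intermediate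

5 | 8-bromo-octa-O-benzyl-EGCG (Br on ring A next to the ring oxygen; 2R,3R) | O=C(O[C@@H]1Cc2c(OCc3ccccc3)cc(OCc3ccccc3)c(Br)c2O[C@@H]1c1cc(OCc2ccccc2)c(OCc2ccccc2)c(OCc2ccccc2)c1)c1cc(OCc2ccccc2)c(OCc2ccccc2)c(OCc2ccccc2)c1 | intermediate

6 | 8-bromo-6-iodo-octa-O-benzyl-EGCG (I between the two ring A benzyloxy groups; 2R,3R) | O=C(O[C@@H]1Cc2c(OCc3ccccc3)c(I)c(OCc3ccccc3)c(Br)c2O[C@@H]1c1cc(OCc2ccccc2)c(OCc2ccccc2)c(OCc2ccccc2)c1)c1cc(OCc2ccccc2)c(OCc2ccccc2)c(OCc2ccccc2)c1 | intermediate

7 | 4β-methoxy-penta-O-benzyl-epigallocatechin (2R,3R,4S; OMe trans to 3-OH) | CO[C@H]1c2c(OCc3ccccc3)cc(OCc3ccccc3)cc2O[C@H](c2cc(OCc3ccccc3)c(OCc3ccccc3)c(OCc3ccccc3)c2)[C@@H]1O | intermediate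

8 | 4β-chloro-penta-O-benzyl-epigallocatechin (Cl trans to 3-OH; labile, formed in the flask) | Cl[C@H]1c2c(OCc3ccccc3)cc(OCc3ccccc3)cc2O[C@H](c2cc(OCc3ccccc3)c(OCc3ccccc3)c(OCc3ccccc3)c2)[C@@H]1O | intermediate

9 | protected dimer: upper unit penta-O-benzyl-epigallocatechin (2R,3R, free 3-OH) bonded through C4 (β, trans to 3-OH) to C6 of the lower unit 8-bromo-octa-O-benzyl-EGCG (2R,3R) | O=C(O[C@@H]1Cc2c(c(Br)c(OCc3ccccc3)c([C@H]3c4c(OCc5ccccc5)cc(OCc5ccccc5)cc4O[C@H](c4cc(OCc5ccccc5)c(OCc5ccccc5)c(OCc5ccccc5)c4)[C@@H]3O)c2OCc6ccccc6)O[C@@H]1c1cc(OCc2ccccc2)c(OCc2ccccc2)c(OCc2ccccc2)c1)c1cc(OCc2ccccc2)c(OCc2ccccc2)c(OCc2ccccc2)c1 | intermediate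

10 | epigallocatechin-(4β→6)-epigallocatechin 3-O-gallate, gallate on the lower unit (upper 2R,3R,4S; lower 2R,3R), CNP0204196.2 | O=C(O[C@@H]1Cc2c(cc(O)c([C@H]3c4c(O)cc(O)cc4O[C@H](c4cc(O)c(O)c(O)c4)[C@@H]3O)c2O)O[C@@H]1c1cc(O)c(O)c(O)c1)c1cc(O)c(O)c(O)c1 | target

## Step count and risks

Total step count: 6.
Longest linear sequence: 5 steps (1 → 2 → 4 → 6 → 9 → 10; step 4 is the one-step branch from 2 to 7).

**Step 5 (most likely to fail).** The aryl iodide is flanked by two benzyloxy groups and C4 by the peri 5-benzyloxy group and the 3-OH. Radical capture at nickel may therefore lose out to radical dimerisation, to reduction back to 2, or to cationic self-condensation of 8 at its own free ring A positions. Any transient silylation of the 3-OH by TMSCl is reversed on the aqueous work-up. Partial loss of the C8 bromine under nickel would be harmless, since step 6 removes it anyway. Fallback: make the bond with C4 as the cation and the lower unit as the arene nucleophile. It sets out from 2, together with 5 obtained by ending step 3 after the NBS stage. Compound 2 is oxidised with DDQ in the presence of 2-ethoxyethanol (CH2Cl2, 25 °C) to 4β-(2-ethoxyethoxy)-penta-O-benzyl-epigallocatechin F1, whose chelating leaving group ionises cleanly with TMSOTf (CH2Cl2, −78 °C). The cation is captured by the only free ring A position of 5 (C6; C8 is blocked by bromine; 5 used in 3–4-fold excess), anti to the 3-OH. This gives 9 directly, where the fallback rejoins the route.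

**Step 3.** Iodination at C6, between two benzyloxy groups, may stall, may be reversed by the acid (protodeiodination), or ring B may compete. Fallback: replace direct iodination by metalation and ipso-iodolysis. It sets out from 5 (isolated after the NBS stage). Treatment with Hg(OCOCF3)2 in CH2Cl2 at 0 °C mercurates the most electron-rich free position irreversibly, giving 6-(trifluoroacetoxymercurio)-8-bromo-octa-O-benzyl-EGCG F2. Adding I2 to this cleaves the C–Hg bond at the same carbon and returns to the route at 6.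

**Step 6.** Thirteen benzyl ethers and an aryl bromide must fall in one operation. HBr can cleave the interflavan bond, and the amine can promote oxidation or C2 epimerisation of the free pyrogallol rings. Fallback: separate the two tasks. It sets out from 9. Radical hydrodebromination with (Me3Si)3SiH and AIBN in toluene at 80 °C gives the bromine-free penta-O-benzyl-epigallocatechin-(4β→6)-octa-O-benzyl-EGCG F3. This is then debenzylated under neutral, amine-free hydrogenolysis (H2, Pd(OH)2/C, THF/MeOH/H2O), returning to the route at 10.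

## Further compounds

F1 | step 5 | 4β-(2-ethoxyethoxy)-penta-O-benzyl-epigallocatechin (2R,3R, ether trans to 3-OH) | CCOCCO[C@H]1c2c(OCc3ccccc3)cc(OCc3ccccc3)cc2O[C@H](c2cc(OCc3ccccc3)c(OCc3ccccc3)c(OCc3ccccc3)c2)[C@@H]1O

F2 | step 3 | 6-(trifluoroacetoxymercurio)-8-bromo-octa-O-benzyl-EGCG (2R,3R) | O=C(O[C@@H]1Cc2c(OCc3ccccc3)c([Hg]OC(=O)C(F)(F)F)c(OCc3ccccc3)c(Br)c2O[C@@H]1c1cc(OCc2ccccc2)c(OCc2ccccc2)c(OCc2ccccc2)c1)c1cc(OCc2ccccc2)c(OCc2ccccc2)c(OCc2ccccc2)c1

F3 | step 6 | penta-O-benzyl-epigallocatechin-(4β→6)-octa-O-benzyl-EGCG, bromine-free protected dimer | O=C(O[C@@H]1Cc2c(cc(OCc3ccccc3)c([C@H]3c4c(OCc5ccccc5)cc(OCc5ccccc5)cc4O[C@H](c4cc(OCc5ccccc5)c(OCc5ccccc5)c(OCc5ccccc5)c4)[C@@H]3O)c2OCc6ccccc6)O[C@@H]1c1cc(OCc2ccccc2)c(OCc2ccccc2)c(OCc2ccccc2)c1)c1cc(OCc2ccccc2)c(OCc2ccccc2)c(OCc2ccccc2)c1
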